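## Retrosynthetic overview

1. Rabdosiin ⇐ deca-O-benzyl rabdosiin by one global Lewis-acid debenzylation (no hydrogenation, so the C3=C4 bond survives).
2. The 1-aryl-1,2-dihydronaphthalene ring ⇐ oxidative four-to-six ring expansion of an all-trans, head-to-head cyclobutane diester (δ-truxinate): the Ar–CH–CH–Ar bond is cut, the freed benzylic carbon bonds to C6 of the neighbouring aryl ring, and H2 is lost.
3. Cyclobutane ⇐ catalytic enantioselective [2+2] photodimerisation of perbenzylated (R)-rosmarinate; this fixes C2, and the ring expansion then sets C1 trans to it.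
4. Rosmarinate ⇐ Steglich ester of di-O-benzylcaffeic acid (Heck: aryl bromide + acrylic acid) with benzyl (R)-3-aryl-lactate (aryl Grignard + methyl (R)-glycidate, then methyl-to-benzyl exchange).
5. Ring order: the four aromatic rings come from catechol; the cyclobutane is formed first and is then expanded to the six-membered ring of the dihydronaphthalene.

Assumption: the SMILES is read as the (1R,2S)-trans-1,2-dihydronaphthalene-2,3-dicarboxylate esterified with two (R)-3-(3,4-dihydroxyphenyl)lactic acid units.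

## Route

Step 1
Reactants: 1 catechol
Product: 2 1,2-bis(benzyloxy)benzene
Conditions: BnBr (2.2 equiv), K2CO3 (3 equiv), DMF, 60 °C
Reagents that add atoms: benzyl bromide, BrCc1ccccc1
Why: Williamson ether synthesis alkylates both phenols; benzyl survives the Grignard, Heck, Lewis-acid and photoredox steps and can be removed at the end without hydrogen.

Step 2
Reactants: 2 1,2-bis(benzyloxy)benzene
Product: 3 4-bromo-1,2-bis(benzyloxy)benzene
Conditions: NBS (1.05 equiv), MeCN, 0 °C to rt, dark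
Reagents that add atoms: N-bromosuccinimide, O=C1CCC(=O)N1Br
Why: Electrophilic aromatic bromination goes para to an ether oxygen at the only unhindered activated position, and the polar solvent in the dark suppresses benzylic bromination.

Step 3
Reactants: 3 4-bromo-1,2-bis(benzyloxy)benzene; 4 methyl (R)-glycidate
Product: 6 methyl (2R)-3-[3,4-bis(benzyloxy)phenyl]-2-hydroxypropanoate, via 3,4-bis(benzyloxy)phenylmagnesium bromide 5 (not isolated)
Conditions: Mg turnings (1.5 equiv, I2), THF, 50 °C; then CuI (10 mol%), 4 (0.8 equiv), −40 to −20 °C; 1 M HCl, 0 °C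
Reagents that add atoms: none
Why: Copper-catalysed Grignard opening of the terminal epoxide (SN2 at the CH2 carbon, faster than ester addition at low temperature) leaves the C2 stereocentre of 4 untouched, so (R) is carried through.

Step 4
Reactants: 6 methyl (2R)-3-[3,4-bis(benzyloxy)phenyl]-2-hydroxypropanoate
Product: 7 benzyl (2R)-3-[3,4-bis(benzyloxy)phenyl]-2-hydroxypropanoate
Conditions: BnOH (10 equiv), Ti(OiPr)4 (10 mol%), toluene, 80 °C, 200 mbar (MeOH removed)
Reagents that add atoms: benzyl alcohol, OCc1ccccc1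
Why: Titanate-catalysed transesterification under neutral conditions does not racemise the α-hydroxy ester and makes the carboxyl group removable together with the phenol ethers.

Step 5
Reactants: 3 4-bromo-1,2-bis(benzyloxy)benzene; 8 acrylic acid
Product: 9 (E)-3-[3,4-bis(benzyloxy)phenyl]prop-2-enoic acid
Conditions: Pd(OAc)2 (2 mol%), P(o-tol)3 (6 mol%), Et3N (3 equiv), DMF, 100 °C; then 1 M HCl
Reagents that add atoms: none
Why: Mizoroki–Heck reaction; syn-insertion followed by syn-β-hydride elimination gives only the E-cinnamic acid.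

Step 6
Reactants: 7 benzyl (2R)-3-[3,4-bis(benzyloxy)phenyl]-2-hydroxypropanoate; 9 (E)-3-[3,4-bis(benzyloxy)phenyl]prop-2-enoic acid
Product: 10 benzyl (2R)-3-[3,4-bis(benzyloxy)phenyl]-2-{[(2E)-3-[3,4-bis(benzyloxy)phenyl]prop-2-enoyl]oxy}propanoate (pentabenzyl (R)-rosmarinate)
Conditions: DCC (1.2 equiv), DMAP (10 mol%), CH2Cl2, 0 °C to rt
Reagents that add atoms: none
Why: Steglich esterification activates the acid only, so the alcohol stereocentre reacts with retention and the E-alkene is unchanged.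

Step 7
Reactants: 10 pentabenzyl (R)-rosmarinate (two molecules)
Product: 11 bis[(2R)-1-(benzyloxy)-3-[3,4-bis(benzyloxy)phenyl]-1-oxopropan-2-yl] (1S,2S,3R,4R)-3,4-bis[3,4-bis(benzyloxy)phenyl]cyclobutane-1,2-dicarboxylate
Conditions: 1-(2-methylphenyl)-3,3-diphenyltetrahydro-1H,3H-pyrrolo[1,2-c][1,3,2]oxazaborole protonated with HNTf2 (25 mol%; catalyst of the handedness required for 11), [Ir(ppy)2(dtbbpy)]PF6 (1 mol%), CH2Cl2 (0.3 M), −78 °C, 450 nm LEDs; chromatography
Reagents that add atoms: none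
Why: Chiral-Lewis-acid-catalysed triplet-sensitised [2+2] photocycloaddition of a cinnamate ester: only the ester bound to the oxazaborolidinium is sensitised, Cα–Cα bonding to the bis-benzylic 1,4-diradical gives the head-to-head dimer, relaxation of that triplet diradical gives the all-trans ring, and the catalyst shields one face of the bound enoate to set (1S,2S,3R,4R).

Step 8
Reactants: 11 the (1S,2S,3R,4R)-cyclobutane diester
Product: 12 bis[(2R)-1-(benzyloxy)-3-[3,4-bis(benzyloxy)phenyl]-1-oxopropan-2-yl] (1R,2S)-6,7-bis(benzyloxy)-1-[3,4-bis(benzyloxy)phenyl]-1,2-dihydronaphthalene-2,3-dicarboxylate (decabenzyl rabdosiin)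
Conditions: 9-mesityl-10-methylacridinium perchlorate (5 mol%), Co(dmgH)2(py)Cl (5 mol%), DCE/HFIP 9:1 (0.02 M), 450 nm LEDs, 0 °C, Ar, stopped at full conversion of 11
Reagents that add atoms: none
Why: Proposed new method: oxidative radical-cation ring expansion of a 1,2-diarylcyclobutane to a 1-aryl-1,2-dihydronaphthalene. The excited acridinium (about +2.0 V vs SCE) oxidises a 3,4-dialkoxyphenyl ring of 11 (about +1.3 V), and the strained C3–C4 bond, benzylic on both sides, breaks to a distonic 1,4-radical cation. The benzylic cation end is attacked by C6 of the aryl ring at the other end (para to its 3-benzyloxy group, six-membered Friedel–Crafts closure) and proton loss re-aromatises. Divalent cobalt of the cobaloxime then abstracts the hydrogen alpha to the ester next to the remaining benzylic radical, giving the conjugated C3=C4 bond and, after protonation, H2, while the acridine radical returns trivalent cobalt to the divalent state. The ester-bearing carbon that stays sp3 is never broken, so C2 (S) comes unchanged from 11 (the C2 axis makes both closure directions identical), and C1 (R) forms trans to it, as in cationic cyclisations to this lignan skeleton. Closest known chemistry: radical-cation rearrangement of anethole-type cyclobutane dimers to 1-aryltetralins, photoredox ring-opening of arylcyclobutanes and arylcyclopropanes, and acridinium/cobaloxime hydrogen-evolving desaturation.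

Step 9
Reactants: 12 decabenzyl rabdosiin
Product: 13 rabdosiin
Conditions: BCl3 (1 M in CH2Cl2, 25 equiv), C6HMe5 (30 equiv), CH2Cl2, −78 to −20 °C; MeOH/H2O quench; reverse-phase HPLC
Reagents that add atoms: none
Why: Lewis-acid debenzylation with pentamethylbenzene as cation scavenger cleaves the eight aryl benzyl ethers and two benzyl esters, while the conjugated double bond, the two secondary alkyl esters and the C1/C2 stereocentres (no base, no hydrogen) are left untouched.

## Compound list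

1 | catechol (benzene-1,2-diol) | Oc1ccccc1O | starting material
2 | 1,2-bis(benzyloxy)benzene | c1ccc(COc2ccccc2OCc2ccccc2)cc1 | intermediate
3 | 4-bromo-1,2-bis(benzyloxy)benzene | Brc1ccc(OCc2ccccc2)c(OCc2ccccc2)c1 | intermediate
4 | methyl (R)-glycidate (methyl (2R)-oxirane-2-carboxylate) | COC(=O)[C@H]1CO1 | starting material
5 | 3,4-bis(benzyloxy)phenylmagnesium bromide | Br[Mg]c1ccc(OCc2ccccc2)c(OCc2ccccc2)c1 | intermediate (not isolated)
6 | methyl (2R)-3-[3,4-bis(benzyloxy)phenyl]-2-hydroxypropanoate | COC(=O)[C@H](O)Cc1ccc(OCc2ccccc2)c(OCc2ccccc2)c1 | intermediate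
7 | benzyl (2R)-3-[3,4-bis(benzyloxy)phenyl]-2-hydroxypropanoate | O=C(OCc1ccccc1)[C@H](O)Cc1ccc(OCc2ccccc2)c(OCc2ccccc2)c1 | intermediate
8 | acrylic acid | C=CC(=O)O | starting material
9 | (E)-3-[3,4-bis(benzyloxy)phenyl]prop-2-enoic acid | OC(=O)/C=C/c1ccc(OCc2ccccc2)c(OCc2ccccc2)c1 | intermediate
10 | benzyl (2R)-3-[3,4-bis(benzyloxy)phenyl]-2-{[(2E)-3-[3,4-bis(benzyloxy)phenyl]prop-2-enoyl]oxy}propanoate (pentabenzyl (R)-rosmarinate) | O=C(O[C@H](Cc1ccc(OCc2ccccc2)c(OCc2ccccc2)c1)C(=O)OCc1ccccc1)/C=C/c1ccc(OCc2ccccc2)c(OCc2ccccc2)c1 | intermediate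
11 | bis[(2R)-1-(benzyloxy)-3-[3,4-bis(benzyloxy)phenyl]-1-oxopropan-2-yl] (1S,2S,3R,4R)-3,4-bis[3,4-bis(benzyloxy)phenyl]cyclobutane-1,2-dicarboxylate | O=C(O[C@H](Cc1ccc(OCc2ccccc2)c(OCc2ccccc2)c1)C(=O)OCc1ccccc1)[C@H]1[C@H](c2ccc(OCc3ccccc3)c(OCc3ccccc3)c2)[C@@H](c2ccc(OCc3ccccc3)c(OCc3ccccc3)c2)[C@@H]1C(=O)O[C@H](Cc1ccc(OCc2ccccc2)c(OCc2ccccc2)c1)C(=O)OCc1ccccc1 | intermediate
12 | bis[(2R)-1-(benzyloxy)-3-[3,4-bis(benzyloxy)phenyl]-1-oxopropan-2-yl] (1R,2S)-6,7-bis(benzyloxy)-1-[3,4-bis(benzyloxy)phenyl]-1,2-dihydronaphthalene-2,3-dicarboxylate | O=C(O[C@H](Cc1ccc(OCc2ccccc2)c(OCc2ccccc2)c1)C(=O)OCc1ccccc1)C1=Cc2cc(OCc3ccccc3)c(OCc3ccccc3)cc2[C@@H](c2ccc(OCc3ccccc3)c(OCc3ccccc3)c2)[C@@H]1C(=O)O[C@H](Cc1ccc(OCc2ccccc2)c(OCc2ccccc2)c1)C(=O)OCc1ccccc1 | intermediate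
13 | rabdosiin, bis[(1R)-1-carboxy-2-(3,4-dihydroxyphenyl)ethyl] (1R,2S)-6,7-dihydroxy-1-(3,4-dihydroxyphenyl)-1,2-dihydronaphthalene-2,3-dicarboxylate | O=C(O[C@H](Cc1ccc(O)c(O)c1)C(=O)O)C1=Cc2cc(O)c(O)cc2[C@@H](c2ccc(O)c(O)c2)[C@@H]1C(=O)O[C@H](Cc1ccc(O)c(O)c1)C(=O)O | target

## Step count and risks

Total steps: 9. Longest linear sequence: 8 (1 → 2 → 3 → 6 → 7 → 10 → 11 → 12 → 13).

**Step 7 (enantioselective head-to-head photodimerisation).** The catalyst system is established for cinnamate esters reacting with styrenes; here the second alkene is another cinnamate. Possible failures are a racemic background dimerisation, binding of the acid to the benzyl ester carbonyl, or cis-fused isomers. The catalyst enantiomer that leads to 11 is assigned by a test reaction (both are equally available). Fallback, setting out from 10: irradiate with fac-Ir(ppy)3 (1 mol%) alone in MeCN at rt (450 nm). This known sensitised dimerisation gives the all-trans head-to-head dimer as a roughly 1:1 pair that differs only in the cyclobutane configuration: 11 and bis[(2R)-1-(benzyloxy)-3-[3,4-bis(benzyloxy)phenyl]-1-oxopropan-2-yl] (1R,2R,3S,4S)-3,4-bis[3,4-bis(benzyloxy)phenyl]cyclobutane-1,2-dicarboxylate F1. The (R)-lactate esters make the two diastereomers separable by preparative HPLC, and F1 can be cycloreverted to 10 at 254 nm and recycled. The route is rejoined at 11.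

**Step 8 (new ring expansion).** Possible failures are cycloreversion of the radical cation to 10 (recoverable), over-oxidation of 12 to the 1-arylnaphthalene, oxidation at the lactate benzylic CH2 groups, or loss of the C2 configuration by elimination before ring closure. Fallback with known chemistry, setting out from 10: BCl3/C6HMe5 in CH2Cl2 at −78 °C removes the five benzyl groups and gives (R)-rosmarinic acid F2. Biomimetic oxidative 8–8′ coupling and cyclisation of the free caffeate (FeCl3·6H2O, 2 equiv, aqueous acetone, rt) then gives 13 together with the (1S,2R)-diastereomer of rabdosiin F3 and other coupling isomers. This is the known route by which caffeate and sinapate esters give 1-aryl-1,2-dihydronaphthalene-2,3-dicarboxylates; it is low-yielding and not stereoselective, so 13 is isolated by reverse-phase HPLC. The route is rejoined at 13.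

**Step 9 (ten-fold debenzylation).** Possible failures are incomplete cleavage, C-benzylation of the catechol rings, or acid damage to the polyphenolic product. Fallback, setting out from 11, where no alkene is present and hydrogenolysis is safe: H2, Pd/C, THF/MeOH gives bis[(1R)-1-carboxy-2-(3,4-dihydroxyphenyl)ethyl] (1S,2S,3R,4R)-3,4-bis(3,4-dihydroxyphenyl)cyclobutane-1,2-dicarboxylate F4. TBSCl/imidazole in DMF gives its octa-O-TBS ether bis-TBS ester F5. The ring expansion under the step 8 conditions (DCE without HFIP) gives deca-TBS rabdosiin F6, and HF·pyridine in THF at 0 °C removes all silyl groups. The route is rejoined at 13.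

## Further compounds

F1 | step 7 | bis[(2R)-1-(benzyloxy)-3-[3,4-bis(benzyloxy)phenyl]-1-oxopropan-2-yl] (1R,2R,3S,4S)-3,4-bis[3,4-bis(benzyloxy)phenyl]cyclobutane-1,2-dicarboxylate | O=C(O[C@H](Cc1ccc(OCc2ccccc2)c(OCc2ccccc2)c1)C(=O)OCc1ccccc1)[C@@H]1[C@@H](c2ccc(OCc3ccccc3)c(OCc3ccccc3)c2)[C@H](c2ccc(OCc3ccccc3)c(OCc3ccccc3)c2)[C@H]1C(=O)O[C@H](Cc1ccc(OCc2ccccc2)c(OCc2ccccc2)c1)C(=O)OCc1ccccc1
F2 | step 8 | (R)-rosmarinic acid | O=C(O[C@H](Cc1ccc(O)c(O)c1)C(=O)O)/C=C/c1ccc(O)c(O)c1
F3 | step 8 | (1S,2R)-diastereomer of rabdosiin | O=C(O[C@H](Cc1ccc(O)c(O)c1)C(=O)O)C1=Cc2cc(O)c(O)cc2[C@H](c2ccc(O)c(O)c2)[C@H]1C(=O)O[C@H](Cc1ccc(O)c(O)c1)C(=O)O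
F4 | step 9 | bis[(1R)-1-carboxy-2-(3,4-dihydroxyphenyl)ethyl] (1S,2S,3R,4R)-3,4-bis(3,4-dihydroxyphenyl)cyclobutane-1,2-dicarboxylate | O=C(O[C@H](Cc1ccc(O)c(O)c1)C(=O)O)[C@H]1[C@H](c2ccc(O)c(O)c2)[C@@H](c2ccc(O)c(O)c2)[C@@H]1C(=O)O[C@H](Cc1ccc(O)c(O)c1)C(=O)O
F5 | step 9 | octa-O-TBS ether bis-TBS ester of F4 | O=C(O[C@H](Cc1ccc(O[Si](C)(C)C(C)(C)C)c(O[Si](C)(C)C(C)(C)C)c1)C(=O)O[Si](C)(C)C(C)(C)C)[C@H]1[C@H](c2ccc(O[Si](C)(C)C(C)(C)C)c(O[Si](C)(C)C(C)(C)C)c2)[C@@H](c2ccc(O[Si](C)(C)C(C)(C)C)c(O[Si](C)(C)C(C)(C)C)c2)[C@@H]1C(=O)O[C@H](Cc1ccc(O[Si](C)(C)C(C)(C)C)c(O[Si](C)(C)C(C)(C)C)c1)C(=O)O[Si](C)(C)C(C)(C)C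
F6 | step 9 | deca-TBS rabdosiin | O=C(O[C@H](Cc1ccc(O[Si](C)(C)C(C)(C)C)c(O[Si](C)(C)C(C)(C)C)c1)C(=O)O[Si](C)(C)C(C)(C)C)C1=Cc2cc(O[Si](C)(C)C(C)(C)C)c(O[Si](C)(C)C(C)(C)C)cc2[C@@H](c2ccc(O[Si](C)(C)C(C)(C)C)c(O[Si](C)(C)C(C)(C)C)c2)[C@@H]1C(=O)O[C@H](Cc1ccc(O[Si](C)(C)C(C)(C)C)c(O[Si](C)(C)C(C)(C)C)c1)C(=O)O[Si](C)(C)C(C)(C)C
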